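The numbers in the tables are simulated with made-up constants.

A fraction of the substrate charge per hour is the unit I read these flasks in, and its inverse is the number I carry.

| flask | substrate | reagent | free catalyst | temperature | remark | time |
|---|---|---|---|---|---|---|
| maple | 13 mM | 22 mM | 1.6 mM | 25 °C | run made earlier |  |
| alder | 20 mM | 22 mM | 3.2 mM | 25 °C | run made earlier |  |
| violet | 20 mM | 22.0 mM | 1.6 mM | 25 °C |  | 15 h |
| amber | 20 mM | 40.0 mM | 1.6 mM | 25 °C |  | 4.0 h |

| run | time / h | product / % | substrate / % |
|---|---|---|---|
| maple | 0.833 | 0.6 | 98.4 |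
| maple | 1.50 | 2.5 | 96.6 |
| maple | 2.50 | 5.4 | 93.7 |
| maple | 3.00 | 6.8 | 91.8 |
| maple | 4.00 | 9.7 | 89.0 |
| maple | 5.00 | 12.4 | 86.2 |
| alder | 0.250 | 0.4 | 100.3 |
| alder | 0.833 | 1.1 | 97.8 |
| alder | 1.33 | 2.9 | 96.0 |
| alder | 2.50 | 7.5 | 90.2 |
| alder | 3.00 | 10.4 | 88.4 |
| alder | 4.00 | 14.0 | 84.2 |
| alder | 5.00 | 17.9 | 80.7 |

(readings scatter by 0.3 percentage points)

* the flask that ends with the higher amount of product, in percent of the substrate charged, or "neither" when 2 percentage points or less lies between them (violet / amber / neither)
* final product, as a percentage of the substrate charged, in violet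
* final product, as a percentage of the substrate charged, in amber

Both runs climb straight after a lag. Maple's product slope from its second to its last reading is 0.0283 h⁻¹, and running it back to zero product gives a lag of 0.616 h. Alder's slope from its third to its last reading is 0.0409 h⁻¹. I reach violet's slope by two ways.

From maple, with the same catalyst and substrate given no effect:
0.0283 h⁻¹ × 0.650 = 0.0184 h⁻¹

From alder, with the same substrate and rate proportional to catalyst:
0.0409 h⁻¹ × 0.500 = 0.0204 h⁻¹

The two differ by a factor of 1.11. From maple to alder the rate in mM per hour rose 2.22-fold, more than the 2.00-fold rise in catalyst. If rate does follow catalyst, the surplus belongs to substrate, and the maple way cheats low. I keep the alder way, which gives the charge time 48.9 h: the hours violet would need to turn over its substrate charge at its steady slope.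

Violet: (15 h − 0.616 h) / 48.9 h = 29.4%, or 26.5% by the maple way.

Neither earlier run varied reagent, so I bracket amber. The unchanged charge time gives amber 6.92%, and a charge time shortened in proportion to reagent, 26.9 h, gives amber 12.6%.

The forecast names violet, with 29% (23% to 36%) for violet and 12% (7% to 18%) for amber: “Violet wins on its much longer time”.

    reagent + free catalyst ⇌ catalyst intermediate A (K = 16.0 L mol⁻¹, k = 120 L mol⁻¹ min⁻¹, Ea = 50.0 kJ mol⁻¹, ΔH = −1.00 kJ mol⁻¹)
    catalyst intermediate A → by-product + catalyst intermediate B (k = 0.0280 min⁻¹, Ea = 100 kJ mol⁻¹)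
    substrate + catalyst intermediate B → catalyst intermediate C (k = 1.50 L mol⁻¹ min⁻¹, Ea = 55.0 kJ mol⁻¹)
    catalyst intermediate C → free catalyst + product (k = 0.0380 min⁻¹, Ea = 97.0 kJ mol⁻¹)
    free catalyst ⇌ dormant form (K = 0.880, k = 4.70 × 10⁻⁴ min⁻¹, Ea = 111 kJ mol⁻¹, ΔH = −25.0 kJ mol⁻¹)
    (constants at 25 °C)

Violet ends at 28.0% and amber at 9.90%. Counted back, violet's charge time over 15 h is 51.5 h against the reckoned 48.9 h, and amber's over 4.0 h is 34.2 h, shorter by a factor of 1.51, with amber differing from violet in its time as well as in its 1.82 times the reagent. At 6.24 h in violet, catalyst intermediate A falls back 270 times faster than it goes on, a pre-equilibrium, while its going on has a half-life of 0.41 h. The neighbour, violet with 55 mM of reagent, reaches 42.9%, a charge time of 33.5 h.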